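The data were computed on assumed constants; noise was put on by code.

A racemate cannot hold its product excess to the end: each product stops at half of the charge, so full conversion means zero excess. The dispute is how soon the excess falls in this flask.

the same everywhere: gas 36 mM (held)

|  | left-handed substrate | right-handed substrate | free catalyst | remark | time |
|---|---|---|---|---|---|
| red | 0.40 M | 0.40 M | 1.7 mol% | run made earlier |  |
| amber | 0.40 M | 0.40 M | 3.8 mol% | run made earlier |  |
| ochre | 0.20 M | 0.20 M | 2.5 mol% | run made earlier |  |
| flask | 0.40 M | 0.40 M | 2.5 mol% |  | 3.0 min |

| run | time / min | left-handed product / % | right-handed product / % |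
|---|---|---|---|
| red | 0.200 | 1.5 | 0 |
| red | 0.333 | 2.4 | 0.7 |
| red | 0.500 | 4.6 | 1.2 |
| red | 0.833 | 6.7 | 2.5 |
| red | 1.33 | 11.5 | 3.9 |
| red | 2.50 | 21.7 | 9.1 |
| amber | 0.167 | 1.2 | 0.9 |
| amber | 0.500 | 5.7 | 2.0 |
| amber | 0.833 | 10.2 | 3.7 |
| amber | 1.33 | 17.0 | 7.0 |
| amber | 2.00 | 25.2 | 9.8 |
| amber | 2.50 | 30.0 | 13.6 |
| ochre | 0.500 | 5.6 | 2.1 |
| ochre | 1.00 | 12.7 | 5.2 |
| ochre | 1.33 | 17.0 | 6.2 |
| ochre | 2.00 | 24.6 | 10.9 |
| ochre | 2.50 | 30.0 | 13.7 |

(each reading ± 0.3 percentage points)

- free catalyst is single-handed; left-handed substrate and right-handed substrate are mirror images of each other, charged as a racemate, each of them at the stated concentration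
- at the start none of reagent is dissolved
- the numbers in the tables scatter with a standard deviation of 0.3 percentage points
- candidate steps: free catalyst + left-handed substrate <-> catalyst intermediate A; free catalyst + right-handed substrate <-> catalyst intermediate B; reagent + catalyst intermediate A -> free catalyst + left-handed product; reagent + catalyst intermediate B -> free catalyst + right-handed product; reagent <-> dormant form; gas <-> reagent; 2 free catalyst <-> resting dimer
- an excess is the difference of the two amounts in percent of their sum
- an excess is below zero if the other one leads

- excess of left-handed product over right-handed product in the product at 10 s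
- excess of left-handed product over right-handed product in the product at 3.0 min
- part of the left-handed substrate and right-handed substrate charged together that has reacted at 3.0 min

Two chemists read these runs. Write L and R for the fractions of left-handed and right-handed substrate left of their own charges, each taken as one minus twice its product share.

The second chemist looks at the amber run. Its product total grows 5.66-fold while time grows 5.00-fold. To him that near-straight line means a saturated catalyst, with the intermediates as its resting state, and so a frozen product ratio. He reads the amber excess at 0.833 min, 46.8%, and expects it in the flask at 3.0 min.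

The first chemist points to the last amber reading, an excess of 37.6%. She holds that the two substrates compete for one catalyst, each used in proportion to what remains of it. Then the amber end gives 2.89 for the selectivity factor, the logarithm of L over the logarithm of R, and this stays constant as both fall. The ochre end, at a different charge, gives 2.86. The amber value puts the starting excess, (s − 1)/(s + 1), at 48.5%.

She made the forecast: “This fits plain kinetic resolution”. It takes about 2.85 for s and prints 47% (38% to 55%), 37.5% (35% to 40.5%) and 43% (39.5% to 46.5%). Its early figure lies lower than the amber reckoning.

The flask gives 48.8%, 38.2% and 44.3%. The forecast stands, and the frozen figure fails at 3.0 min. The frozen view keeps the earliest stretch, where 10 s still shows 48.8%.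

    free catalyst + left-handed substrate ⇌ catalyst intermediate A (K = 19.0 L mol⁻¹, k = 256 L mol⁻¹ s⁻¹)
    free catalyst + right-handed substrate ⇌ catalyst intermediate B (K = 18.0 L mol⁻¹, k = 102 L mol⁻¹ s⁻¹)
    reagent + catalyst intermediate A → free catalyst + left-handed product (k = 19.4 L mol⁻¹ s⁻¹)
    reagent + catalyst intermediate B → free catalyst + right-handed product (k = 6.97 L mol⁻¹ s⁻¹)
    reagent ⇌ dormant form (K = 14.0, k = 0.00618 s⁻¹)
    gas ⇌ reagent, rate k6*(csat - [reagent]) (kL = 0.112 s⁻¹)
    2 free catalyst ⇌ resting dimer (K = 220 L mol⁻¹, k = 1.86 L mol⁻¹ s⁻¹)

In the flask, the unbound fractions at 3.0 min, 39% and 72%, give 2.82 for s, against the 2.89 read from the amber run. The excess follows substrate depletion because catalyst intermediate B returns to free catalyst and right-handed substrate: without that return, the flask ends at −79.7%, not 38.2%.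

In a neighbour flask, like this one but charged with 1.5 mol% of free catalyst, R = 80% at 3.0 min, so s gives L = 52.6% and an excess of 40.7%. The computed flask has 53% and 41.5%.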